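**Strategy.** The 25-membered ring (ring O, C1 carbonyl, C2–C24 methylenes) has no stereocentre and no handle other than the ester. It is therefore cut inside the polymethylene arc at the CH2–CH2 bond C16–C17, which splits it into two catalogue pieces: a C16 ω-bromo acid and a C8 ω-alkenol. After esterification, one operation (anti-Markovnikov hydroboration, then Pd-catalysed alkyl–alkyl Suzuki–Miyaura coupling under pseudo-high dilution) closes the macrocycle and delivers that bond at its final sp3–sp3 oxidation level, so no post-cyclization adjustment is needed. The precursor is the acyclic ester oct-7-en-1-yl 16-bromohexadecanoate.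

Key step: step 2

Remark: atoms are numbered as in the hydroxy acid (C1 = lactone carbonyl, C24 = O-bearing carbon). The target has no stereocentre. 16-Bromohexadecanoic acid and oct-7-en-1-ol are taken as catalogue compounds.

Step 1
Reactants: 1 16-bromohexadecanoic acid; 2 oct-7-en-1-ol
Product: 3 oct-7-en-1-yl 16-bromohexadecanoate
Conditions: DCC, DMAP (cat.), CH2Cl2, 0 °C → rt
Reagents that add atoms: none
Why: Steglich esterification, in which DCC turns the acid into an O-acylisourea that DMAP relays as an acylpyridinium to the primary alcohol, under conditions that leave the primary bromide and the terminal alkene untouched; no stereocentre is involved.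

Step 2
Reactants: 3 oct-7-en-1-yl 16-bromohexadecanoate
Product: 5 24-tetracosanolide, via B-alkyl-9-BBN bromo ester 4 (not isolated)
Conditions: 9-BBN dimer (0.53 equiv), THF, 0 °C → rt; then syringe-pump addition to Pd(OAc)2 (20 mol %), PCy3 (40 mol %), K3PO4·H2O, THF, 60 °C, final 2 mM
Reagents that add atoms: none
Why: Proposed new method: 9-BBN adds anti-Markovnikov to the terminal alkene of 3, placing boron on the terminal carbon (the future C17) and leaving ester and primary bromide untouched, to give B-alkyl-9-BBN 4. Pd(0)/PCy3 then inserts into the C16–Br bond by an SN2-type oxidative addition, the hydroxide-activated borate end of the same molecule transfers C17 to palladium, and reductive elimination forms the C16–C17 bond as a finished CH2–CH2 link. The closest known reaction types are the intermolecular Pd/PCy3/K3PO4·H2O alkyl–alkyl Suzuki–Miyaura coupling of β-hydrogen-bearing primary alkyl bromides with B-alkyl-9-BBN reagents, which tolerates esters, and the B-alkyl Suzuki macrocyclization of ω-boryl alkenyl halides; their use together for an sp3–sp3 ring closure is the untested element. The 25-membered oxacycle is closed end to end, by reductive elimination from a 26-membered dialkylpalladacycle, between two primary carbons. No stereocentre is formed. The step needs cyclization to outrun oligomerization, β-hydride elimination and protodebromination: the strain-free, unsubstituted polymethylene ring should have an effective molarity well above the low-millimolar stationary concentration kept by slow addition, heating to 60 °C offsets the slow bimolecular oxidative addition at that dilution, the bulky electron-rich PCy3 ligand disfavours β-hydride elimination, and regiochemistry is fixed because hydroboration has already placed boron only on the terminal carbon.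

**Compound list**
1 | 16-bromohexadecanoic acid | OC(=O)CCCCCCCCCCCCCCCBr | starting material
2 | oct-7-en-1-ol | C=CCCCCCCO | starting material
3 | oct-7-en-1-yl 16-bromohexadecanoate | C=CCCCCCCOC(=O)CCCCCCCCCCCCCCCBr | intermediate
4 | 8-(9-borabicyclo[3.3.1]nonan-9-yl)octyl 16-bromohexadecanoate (B-alkyl-9-BBN bromo ester, formed in the flask, not isolated) | BrCCCCCCCCCCCCCCCC(=O)OCCCCCCCCB1C2CCCC1CCC2 | intermediate
5 | 24-tetracosanolide (oxacyclopentacosan-2-one) | O=C1CCCCCCCCCCCCCCCCCCCCCCCO1 | target

**Total step count:** 2
**Longest linear sequence:** 2

**Steps most likely to fail** (the route has only two steps, so both are ranked and there is no third):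

1. Step 2 (bears the label). The ring closure may lose to intermolecular coupling, giving linear and cyclic oligomers, if oxidative addition at high dilution is slower than the addition rate. Alkyl–palladium intermediates may also be diverted by β-hydride elimination or protodebromination, and the alkylborane may be lost by protodeboronation during the long reaction time. The fallback uses known chemistry only, sets out from 2 and returns to the route at 5. Bromine in CH2Cl2 at 0 °C should convert 2 into racemic 7,8-dibromooctan-1-ol F1. Double dehydrobromination with NaNH2 in liquid NH3 (NH4Cl quench) should give oct-7-yn-1-ol F2, which is also a catalogue compound. DCC/DMAP esterification of F2 with commercial hexadec-15-ynoic acid (C#CCCCCCCCCCCCCCC(=O)O) should give oct-7-yn-1-yl hexadec-15-ynoate F3. Glaser–Eglinton macrocyclization (Cu(OAc)2, pyridine/Et2O, slow addition, high dilution) should then close the ring at the same C16–C17 bond, now the central sp–sp bond of a rigid 1,3-diyne, to give tetracosa-15,17-diyn-24-olide F4. Exhaustive hydrogenation (H2, Pd/C, EtOAc) should deliver 5.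

2. Step 1. The O-acylisourea may rearrange to an unreactive N-acylurea before the alcohol is acylated, and the waxy product may be hard to free from the urea. The fallback activates the acid in a different way; it sets out from 1 and returns at 3. Oxalyl chloride with catalytic DMF in CH2Cl2 should convert 1 into 16-bromohexadecanoyl chloride F5, which is then treated with 2 and pyridine in CH2Cl2 at 0 °C to give 3.

**Further compounds**
F1 | step 2 | 7,8-dibromooctan-1-ol (racemic) | OCCCCCCC(Br)CBr
F2 | step 2 | oct-7-yn-1-ol | C#CCCCCCCO
F3 | step 2 | oct-7-yn-1-yl hexadec-15-ynoate | C#CCCCCCCOC(=O)CCCCCCCCCCCCCC#C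
F4 | step 2 | tetracosa-15,17-diyn-24-olide (oxacyclopentacosa-16,18-diyn-2-one) | O=C1CCCCCCCCCCCCCC#CC#CCCCCCCO1
F5 | step 1 | 16-bromohexadecanoyl chloride | O=C(Cl)CCCCCCCCCCCCCCCBr
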